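**Strategy.** Ring A is closed on a preformed ring B by joining C3 to C4 (decalin numbering; C11 is the exocyclic methylene carbon). The step exploits the C4=C11 methylene that sits next to the quaternary C5: it is the imprint of an ethynyl group on C5 that has been attacked at its inner carbon by a primary C3 radical. A 6-exo-dig radical cyclisation of a 3-bromopropyl chain on C10 therefore delivers ring A and the methylene in one operation, with no ketone to protect or olefinate. The precursor, a 4-ethynyl-4-methylcyclohexenone, comes from an enantioselective Diels–Alder reaction; reductive benzylation, deoxygenative methylation and quinone unveiling finish the route.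

Key step: step 8

Numbering: ring carbons C1–C10 as in the target decalin, C11 = exocyclic methylene carbon on C4; α is the face of H-10, β the face of the C5 methyl group.

Assumption: the (S)-oxazaborolidinium catalyst of step 5 is taken to direct the diene to the Cα-Re face of a 2-substituted acrolein (the sense assumed for methacrolein with cyclopentadiene), which gives (S)-C5; if the sense were the reverse, the (R)-catalyst would be used with nothing else changed.

Step 1
Reactants: 1 1,2,4,5-tetramethoxybenzene
Product: 3 (2,3,5,6-tetramethoxyphenyl)methanol, via aryllithium 2 (not isolated)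
Conditions: n-BuLi, TMEDA, THF, 0 °C; (CH2O)n, 0 °C to rt; aq NH4Cl
Reagents that add atoms: formaldehyde (from paraformaldehyde) C=O
Why: Directed ortho-lithiation at a ring C–H flanked by two methoxy groups (both free positions are equivalent), then addition of the aryllithium to formaldehyde, gives the benzylic alcohol.

Step 2
Reactants: 3 (2,3,5,6-tetramethoxyphenyl)methanol
Product: 4 3-(bromomethyl)-1,2,4,5-tetramethoxybenzene
Conditions: PBr3, Et2O, 0 °C
Reagents that add atoms: phosphorus tribromide BrP(Br)Br
Why: Standard conversion of an electron-rich benzylic alcohol into the bromide via its phosphite ester (nucleophilic substitution); the bromide is used fresh.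

Step 3
Reactants: 5 5-bromopent-1-ene; 6 3-methylbut-3-en-2-one
Product: 7 (E)-7-bromo-3-methylhept-3-en-2-one
Conditions: second-generation Hoveyda–Grubbs catalyst RuCl2(=CH-C6H4-2-OiPr)(SIMes) (5 mol %), 6 (4 equiv), CH2Cl2, 40 °C
Reagents that add atoms: none
Why: Olefin cross-metathesis of a terminal alkene with an excess of a 1,1-disubstituted enone, which does not homodimerise, should give the trisubstituted enone as the thermodynamically favoured (E)-isomer.

Step 4
Reactants: 7 (E)-7-bromo-3-methylhept-3-en-2-one
Product: 8 [(3E)-7-bromo-3-methylhepta-1,3-dien-2-yl]oxy-triisopropylsilane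
Conditions: TIPSOTf, Et3N, CH2Cl2, 0 °C
Reagents that add atoms: triisopropylsilyl triflate CC(C)[Si](C(C)C)(C(C)C)OS(=O)(=O)C(F)(F)F
Why: Soft enolisation of the methyl ketone on its α'-methyl group gives the cross-conjugated 2-silyloxy-1,3-diene with the alkene geometry retained.

Step 5
Reactants: 8 [(3E)-7-bromo-3-methylhepta-1,3-dien-2-yl]oxy-triisopropylsilane; 9 methacrolein
Product: 10 (1S,2S)-2-(3-bromopropyl)-1,3-dimethyl-4-(triisopropylsilyloxy)cyclohex-3-ene-1-carbaldehyde
Conditions: (S)-3,3-diphenyl-1-(o-tolyl)tetrahydro-1H,3H-pyrrolo[1,2-c][1,3,2]oxazaborole·Tf2NH (20 mol %), CH2Cl2, −78 °C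
Reagents that add atoms: none
Why: Catalytic enantioselective Diels–Alder reaction of a 2-substituted acrolein, in which the 2-silyloxy group (para) and the terminal alkyl group (ortho) direct the same regiochemistry and the chiral boron Lewis acid shields one face of the enal, sets the quaternary centre (C5, S); the exo mode is expected, but the C10 centre is erased in step 6, so the exo/endo ratio does not matter.

Step 6
Reactants: 10 (1S,2S)-2-(3-bromopropyl)-1,3-dimethyl-4-(triisopropylsilyloxy)cyclohex-3-ene-1-carbaldehyde
Product: 11 (S)-2-(3-bromopropyl)-1,3-dimethyl-4-oxocyclohex-2-ene-1-carbaldehyde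
Conditions: Pd(OAc)2 (1.1 equiv), MeCN, 40 °C
Reagents that add atoms: none
Why: Saegusa–Ito oxidation, in which palladation of the silyl enol ether at C9 anti to the side chain places palladium syn to H-10 and β-hydride elimination gives the tetrasubstituted enone, removing the C10 centre on purpose while aldehyde, bromide and C5 are untouched.

Step 7
Reactants: 11 (S)-2-(3-bromopropyl)-1,3-dimethyl-4-oxocyclohex-2-ene-1-carbaldehyde
Product: 12 (R)-3-(3-bromopropyl)-4-ethynyl-2,4-dimethylcyclohex-2-en-1-one
Conditions: dimethyl (1-diazo-2-oxopropyl)phosphonate, K2CO3, MeOH, 0 °C to rt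
Reagents that add atoms: dimethyl (1-diazo-2-oxopropyl)phosphonate COP(=O)(OC)C(=[N+]=[N-])C(C)=O
Why: Ohira–Bestmann (Seyferth–Gilbert) homologation of the non-enolisable neopentyl aldehyde gives the terminal alkyne, the fully substituted enone β-carbon being too hindered to react; C5 keeps its configuration (the descriptor changes only through the priority rules).

Step 8
Reactants: 12 (R)-3-(3-bromopropyl)-4-ethynyl-2,4-dimethylcyclohex-2-en-1-one
Product: 13 (R)-1,4a-dimethyl-5-methylidene-4,4a,5,6,7,8-hexahydronaphthalen-2(3H)-one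
Conditions: Bu3SnH (1.3 equiv) and AIBN (0.2 equiv) by syringe pump over 10 h, PhH (0.005 M), 80 °C
Reagents that add atoms: none
Why: The tributyltin radical abstracts bromine to give the primary C3 radical, which adds to the inner alkyne carbon C4, and the σ-vinyl radical at C11 then takes hydrogen from Bu3SnH to leave the exocyclic methylene. The closest known reaction type is the tin-hydride-mediated 6-exo-dig cyclisation of hept-6-ynyl radicals (Stork-type radical cyclisation onto alkynes). Ring A closes in the 6-exo mode onto the ring-B cyclohexenone through the new C3–C4 bond. No stereocentre is formed, since C5 was set in step 5 and C10 is still sp2. The selectivity needed is cyclisation ahead of hydrogen transfer to the open-chain radical and of alkyne hydrostannation; the low stationary tin hydride concentration, the gem-disubstituent effect of quaternary C5 and the rigid cyclohexenone that holds chain and alkyne on adjacent ring atoms should secure it. The enone is not a competing acceptor because it offers only 4-exo or 5-endo closures.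

Step 9
Reactants: 13 (R)-1,4a-dimethyl-5-methylidene-4,4a,5,6,7,8-hexahydronaphthalen-2(3H)-one; 4 3-(bromomethyl)-1,2,4,5-tetramethoxybenzene
Product: 15 (1S,4aS,8aR)-1,4a-dimethyl-5-methylidene-1-[(2,3,5,6-tetramethoxyphenyl)methyl]octahydronaphthalen-2(1H)-one, via lithium enolate 14 (not isolated)
Conditions: Li, NH3(l)/THF, t-BuOH (1 equiv), −78 to −33 °C; isoprene; then 4, THF, −78 to −33 °C
Reagents that add atoms: none
Why: Stork reductive alkylation, in which dissolving-metal reduction protonates C10 axially to give the trans-fused enolate and the benzyl bromide then attacks C9 from the α-face anti to the axial C5 methyl, sets C10 (H α) and C9 (CH2Ar α, CH3 β) without reducing the isolated 1,1-disubstituted alkene.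

Step 10
Reactants: 15 (1S,4aS,8aR)-1,4a-dimethyl-5-methylidene-1-[(2,3,5,6-tetramethoxyphenyl)methyl]octahydronaphthalen-2(1H)-one
Product: 17 methyl (1S,4aS,8aR)-1,2,4a-trimethyl-5-methylidene-1-[(2,3,5,6-tetramethoxyphenyl)methyl]decahydronaphthalen-2-yl oxalate (C2 epimers), via dichlorocerium alkoxide 16 (not isolated)
Conditions: MeLi, CeCl3, THF, −78 °C; then ClC(O)CO2Me, −78 °C to rt
Reagents that add atoms: methyllithium C[Li]; methyl chlorooxoacetate COC(=O)C(Cl)=O
Why: Organocerium 1,2-addition to the hindered, enolisable C8 ketone followed by acylation of the alkoxide in the same flask gives the tertiary methyl oxalate; the C8 configuration is irrelevant because this centre becomes a radical in step 11.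

Step 11
Reactants: 17 methyl (1S,4aS,8aR)-1,2,4a-trimethyl-5-methylidene-1-[(2,3,5,6-tetramethoxyphenyl)methyl]decahydronaphthalen-2-yl oxalate
Product: 18 1,2,4,5-tetramethoxy-3-{[(1R,2S,4aS,8aS)-1,2,4a-trimethyl-5-methylidenedecahydronaphthalen-1-yl]methyl}benzene
Conditions: Bu3SnH, AIBN, PhMe, 110 °C
Reagents that add atoms: none
Why: Dolan–MacMillan radical deoxygenation of a tertiary methyl oxalate, in which the planar C8 radical should take hydrogen from Bu3SnH on the α-face anti to the adjacent axial C9 methyl, gives the equatorial 8β-methyl group (also the more stable epimer) and leaves the exocyclic alkene untouched.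

Step 12
Reactants: 18 1,2,4,5-tetramethoxy-3-{[(1R,2S,4aS,8aS)-1,2,4a-trimethyl-5-methylidenedecahydronaphthalen-1-yl]methyl}benzene
Product: 19 2,5-dimethoxy-3-{[(1R,2S,4aS,8aS)-1,2,4a-trimethyl-5-methylidenedecahydronaphthalen-1-yl]methyl}cyclohexa-2,5-diene-1,4-dione
Conditions: (NH4)2Ce(NO3)6, MeCN/H2O, 0 °C
Reagents that add atoms: water O
Why: Oxidative demethylation of the tetramethoxyarene by tetravalent cerium should give the para-quinone, both para pairs of methoxy groups leading to the same quinone by symmetry, with the alkene untouched.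

Step 13
Reactants: 19 2,5-dimethoxy-3-{[(1R,2S,4aS,8aS)-1,2,4a-trimethyl-5-methylidenedecahydronaphthalen-1-yl]methyl}cyclohexa-2,5-diene-1,4-dione
Product: 20 ilimaquinone
Conditions: KOH, MeOH/H2O, rt; then 1 M HCl
Reagents that add atoms: potassium hydroxide [K+].[OH-]
Why: Vinylogous ester saponification by addition–elimination, in which hydroxide should displace the methoxy group next to the alkyl substituent (twisted out of conjugation, hence the more electrophilic) and the resulting vinylogous acid anion resists a second hydrolysis.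

**Compound list**

1 | 1,2,4,5-tetramethoxybenzene | COc1cc(OC)c(OC)cc1OC | starting material
2 | (2,3,5,6-tetramethoxyphenyl)lithium | COc1cc(OC)c(OC)c([Li])c1OC | intermediate
3 | (2,3,5,6-tetramethoxyphenyl)methanol | COc1cc(OC)c(OC)c(CO)c1OC | intermediate
4 | 3-(bromomethyl)-1,2,4,5-tetramethoxybenzene | COc1cc(OC)c(OC)c(CBr)c1OC | intermediate
5 | 5-bromopent-1-ene | C=CCCCBr | starting material
6 | 3-methylbut-3-en-2-one | CC(=O)C(C)=C | starting material
7 | (E)-7-bromo-3-methylhept-3-en-2-one | CC(=O)/C(C)=C/CCCBr | intermediate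
8 | [(3E)-7-bromo-3-methylhepta-1,3-dien-2-yl]oxy-triisopropylsilane | C=C(O[Si](C(C)C)(C(C)C)C(C)C)/C(C)=C/CCCBr | intermediate
9 | methacrolein (2-methylprop-2-enal) | CC(=C)C=O | starting material
10 | (1S,2S)-2-(3-bromopropyl)-1,3-dimethyl-4-(triisopropylsilyloxy)cyclohex-3-ene-1-carbaldehyde (exo adduct; C2 is erased in step 6) | BrCCC[C@H]1C(C)=C(O[Si](C(C)C)(C(C)C)C(C)C)CC[C@]1(C)C=O | intermediate
11 | (S)-2-(3-bromopropyl)-1,3-dimethyl-4-oxocyclohex-2-ene-1-carbaldehyde | BrCCCC1=C(C)C(=O)CC[C@]1(C)C=O | intermediate
12 | (R)-3-(3-bromopropyl)-4-ethynyl-2,4-dimethylcyclohex-2-en-1-one | BrCCCC1=C(C)C(=O)CC[C@]1(C)C#C | intermediate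
13 | (R)-1,4a-dimethyl-5-methylidene-4,4a,5,6,7,8-hexahydronaphthalen-2(3H)-one | C=C1CCCC2=C(C)C(=O)CC[C@]12C | intermediate
14 | lithium enolate of the trans-fused decalone (O–Li on C8, C8=C9 double bond, H-10 anti to the C5 methyl) | C=C1CCC[C@H]2C(C)=C(O[Li])CC[C@]12C | intermediate
15 | (1S,4aS,8aR)-1,4a-dimethyl-5-methylidene-1-[(2,3,5,6-tetramethoxyphenyl)methyl]octahydronaphthalen-2(1H)-one | C=C1CCC[C@H]2[C@](C)(Cc3c(OC)c(OC)cc(OC)c3OC)C(=O)CC[C@]12C | intermediate
16 | dichlorocerium alkoxide of the C8 tertiary methyl carbinol (C8 epimers) | C=C1CCC[C@H]2[C@](C)(Cc3c(OC)c(OC)cc(OC)c3OC)C(C)(O[Ce](Cl)Cl)CC[C@]12C | intermediate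
17 | methyl (1S,4aS,8aR)-1,2,4a-trimethyl-5-methylidene-1-[(2,3,5,6-tetramethoxyphenyl)methyl]decahydronaphthalen-2-yl oxalate (C2 epimers) | C=C1CCC[C@H]2[C@](C)(Cc3c(OC)c(OC)cc(OC)c3OC)C(C)(OC(=O)C(=O)OC)CC[C@]12C | intermediate
18 | 1,2,4,5-tetramethoxy-3-{[(1R,2S,4aS,8aS)-1,2,4a-trimethyl-5-methylidenedecahydronaphthalen-1-yl]methyl}benzene | C=C1CCC[C@H]2[C@](C)(Cc3c(OC)c(OC)cc(OC)c3OC)[C@@H](C)CC[C@]12C | intermediate
19 | 2,5-dimethoxy-3-{[(1R,2S,4aS,8aS)-1,2,4a-trimethyl-5-methylidenedecahydronaphthalen-1-yl]methyl}cyclohexa-2,5-diene-1,4-dione | C=C1CCC[C@H]2[C@](C)(CC3=C(OC)C(=O)C=C(OC)C3=O)[C@@H](C)CC[C@]12C | intermediate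
20 | ilimaquinone, 2-hydroxy-5-methoxy-3-{[(1R,2S,4aS,8aS)-1,2,4a-trimethyl-5-methylidenedecahydronaphthalen-1-yl]methyl}cyclohexa-2,5-diene-1,4-dione | C=C1CCC[C@H]2[C@](C)(CC3=C(O)C(=O)C=C(OC)C3=O)[C@@H](C)CC[C@]12C | target

**Step count.** 13 steps in total; the longest linear sequence is 11 steps (steps 3 to 13), and steps 1 and 2 make the benzyl bromide used in step 9.

**Steps most likely to fail**

Step 8. The primary radical may be reduced by tin hydride before the rather slow 6-exo-dig closure, or the tin radical may add to the terminal alkyne. The fallback removes the hydride donor from the cyclisation. It sets out from 12: a Finkelstein exchange (NaI, acetone) gives (R)-4-ethynyl-3-(3-iodopropyl)-2,4-dimethylcyclohex-2-en-1-one F1. Iodine-atom-transfer cyclisation ((Bu3Sn)2, 10 mol %, PhH, sunlamp, 80 °C) then gives (S)-5-(iodomethylidene)-1,4a-dimethyl-4,4a,5,6,7,8-hexahydronaphthalen-2(3H)-one F2 as an E/Z mixture. A short treatment of the vinyl iodide with Bu3SnH and AIBN removes iodine and comes back to the route at 13.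

Step 11. Hydrogen-atom transfer to the planar C8 radical may show poor facial selectivity, and the very hindered oxalate of step 10 may form sluggishly. The fallback sets C8 under thermodynamic control and sets out from 15. A Wittig reaction with MeOCH2PPh3Cl and KOtBu in THF gives the C8 methoxymethylidene enol ether F3. Mild hydrolysis (1 M HCl, THF) and equilibration (K2CO3, MeOH) give the equatorial 8β-carbaldehyde F4. Wolff–Kishner reduction (N2H4·H2O, KOH, diethylene glycol, 200 °C) converts the formyl group into the methyl group and comes back to the route at 18.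

Step 13. Hydroxide may attack the unhindered methoxy-bearing ring carbon instead of the one next to the alkyl group, which would give the regioisomeric hydroxy-methoxy-quinone. The fallback reverses the order of events and sets out from 19. Exhaustive hydrolysis (2 M NaOH, dioxane, 60 °C, then HCl) gives the 2,5-dihydroxyquinone F5. Acid-catalysed vinylogous esterification (MeOH, BF3·OEt2 cat., rt) then methylates the unhindered hydroxyl, remote from the alkyl group, and arrives at 20.

**Further compounds**

F1 | step 8 | (R)-4-ethynyl-3-(3-iodopropyl)-2,4-dimethylcyclohex-2-en-1-one | ICCCC1=C(C)C(=O)CC[C@]1(C)C#C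
F2 | step 8 | (S)-5-(iodomethylidene)-1,4a-dimethyl-4,4a,5,6,7,8-hexahydronaphthalen-2(3H)-one (E/Z mixture) | IC=C1CCCC2=C(C)C(=O)CC[C@]12C
F3 | step 11 | C8 methoxymethylidene enol ether of the benzylated trans-decalin (E/Z mixture) | C=C1CCC[C@H]2[C@](C)(Cc3c(OC)c(OC)cc(OC)c3OC)C(=COC)CC[C@]12C
F4 | step 11 | 8β-carbaldehyde of the benzylated trans-decalin (formyl equatorial) | C=C1CCC[C@H]2[C@](C)(Cc3c(OC)c(OC)cc(OC)c3OC)[C@@H](C=O)CC[C@]12C
F5 | step 13 | 2,5-dihydroxy-3-{[(1R,2S,4aS,8aS)-1,2,4a-trimethyl-5-methylidenedecahydronaphthalen-1-yl]methyl}cyclohexa-2,5-diene-1,4-dione | C=C1CCC[C@H]2[C@](C)(CC3=C(O)C(=O)C=C(O)C3=O)[C@@H](C)CC[C@]12C
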